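The readings were computed for an exercise, and the scatter is random.

A ratio of 2.24 in catalyst loading between the south and north runs, both charged with 0.10 M of substrate, goes with a ratio of 2.33 in L, the natural logarithm of substrate charged over substrate left, at 40.0 min.

| flask | substrate | reagent | free catalyst | remark | time |
|---|---|---|---|---|---|
| north | 0.10 M | 1.5 equiv | 1.7 mol% | run made earlier |  |
| south | 0.10 M | 1.5 equiv | 3.8 mol% | run made earlier |  |
| south-west | 0.15 M | 1.5 equiv | 2.5 mol% | run made earlier |  |
| flask | 0.10 M | 1.50 equiv | 2.5 mol% |  | 1.0 h |

| run | time / min | substrate / % | product / % |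
|---|---|---|---|
| north | 3.00 | 98.9 | 0.3 |
| north | 10.0 | 96.7 | 2.4 |
| north | 15.0 | 95.6 | 3.6 |
| north | 25.0 | 92.2 | 7.0 |
| north | 40.0 | 88.2 | 11.6 |
| south | 8.00 | 94.2 | 4.1 |
| south | 15.0 | 90.3 | 8.6 |
| south | 20.0 | 86.3 | 11.5 |
| south | 30.0 | 79.8 | 18.0 |
| south | 40.0 | 74.6 | 24.1 |
| south-west | 3.00 | 98.1 | 1.0 |
| south-west | 10.0 | 94.2 | 4.9 |
| south-west | 15.0 | 91.3 | 7.2 |
| south-west | 25.0 | 86.7 | 12.2 |
| south-west | 40.0 | 79.6 | 19.9 |

(scatter of a reading: 0.3 percentage points)

1. part of the substrate that has reacted at 1.0 h
2. share of the unused reagent that is free and not bound as idle adduct, at 1.0 h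

- the numbers in the tables scatter by 0.3 percentage points (one standard deviation)
- the earlier runs do not show how much of reagent is bound; that part of a forecast is a guess

The loss of substrate therefore seems to follow the catalyst charged, and if that loss is taken as first-order in substrate, the natural clock is the catalyst-time τ, the catalyst-to-substrate ratio multiplied by the time. τ is 0.680 min for the north run at that reading and 1.50 min for the flask at 1.0 h. L divided by τ is a specific rate κ, which is 0.185 min⁻¹ in the north run, and that value puts c in the flask at 24.2%.

The objection is that the north run has used 11.8% of its substrate, and this answer is twice that. The south-west run, at 0.15 M and 2.5 mol%, shows κ = 0.228 min⁻¹, higher than the north value. That run differs from the north run in both settings, so the readings do not say which one moves κ, but κ may not hold steady as the flask runs down.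

Putting the first answer back in asks for a run that has reached that depth, and the south run has used 25.4% of its substrate at its last reading, against the first answer of 24.2%. The south run at its last reading has the same substrate charge and τ = 1.52 min, a ratio of 0.987 to the flask. Its specific rate, L over τ at that reading, 0.193 min⁻¹, gives c = 25.1% for the flask, and that is the value held here, 0.90 percentage points above the first. No reading shows bound reagent, so fr stays a guess.

The forecast gave c = 24.5% (22.5% to 26.5%) and fr = 85% (45% to 99%), the latter as “mostly free, with wide limits”.

The flask gives c = 25.2% and fr = 93.8%.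

    reagent + free catalyst → catalyst intermediate A (k = 0.0738 L mol⁻¹ s⁻¹)
    catalyst intermediate A ⇌ by-product + catalyst intermediate B (K = 0.241 M, k = 0.0262 s⁻¹)
    substrate + catalyst intermediate B → catalyst intermediate C (k = 0.147 L mol⁻¹ s⁻¹)
    catalyst intermediate C → free catalyst + product (k = 0.00743 s⁻¹)
    reagent + by-product ⇌ idle adduct, settled at all times (K = 3.60 L mol⁻¹)

Read back from the flask, κ is 0.194 min⁻¹, close to the south value. The neighbouring flask holds the same charges but 6.2 mol% of free catalyst, so its τ at 1.0 h is 3.72 min, and κ from the south run gives it c = 51.2%. Its simulated c is 54.8%, which means a κ of 0.214 min⁻¹, higher than the south value. That neighbour ends with 45.2% substrate, 53.2% product and fr = 86.3%.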